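**Plan**
- **Cuts:** the two aryl O‑acetyl masks come off last. Before that the alkyl chain (OCH2 = C1) is cut at C2–C3 into two free acids, (S)‑16‑methyloctadecanoic acid and 3‑[(2,3‑diacetoxybenzoyl)oxy]propanoic acid. Their CO2H carbons are traceless activating groups, lost as CO2.
- **Further cuts:** the fatty acid is cut at C4–C5 (Grignard opening of β‑propiolactone) and at C15–C16 (Grignard/1,11‑dibromoundecane coupling). The head‑group acid is cut at the benzoate C(=O)–O bond.
- **Forward order:** C15–C16, then C4–C5, then C2–C3. A mixed Kolbe electrolysis joins the whole C18 anteiso tail to the whole O–CH2–CH2–benzoate head in one operation; no ring is formed anywhere in the route.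
- **Enabling feature:** C2 and C3 are unbranched CH2 carbons, so both are available as primary radicals that couple rather than over‑oxidise. The C1H2–C2H2 pair next to the benzoate oxygen gives a β‑aroyloxyethyl radical whose 1,2‑acyloxy shift is degenerate. The benzene ring carries the ester and two OAc groups in place of the C2'/C3' catechol OH groups and is too electron‑poor to be attacked at the anode.
- **Stereochemistry:** the only stereocentre, C17 (S), is bought as (S)‑1‑bromo‑2‑methylbutane. It never sits next to a reacting centre (β to Mg in the first coupling, fourteen bonds from the radical centre in the electrolysis).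

Key step: step 6

Remark: the centre written CC[C@H](C)C… is read as (S). Commercial (S)‑(+)‑1‑bromo‑2‑methylbutane has the same spatial arrangement (long chain > ethyl > methyl > H throughout).

**Step 1**
Reactants: 1 (S)‑1‑bromo‑2‑methylbutane; 2 1,11‑dibromoundecane (3 equiv)
Product: 4 (S)‑1‑bromo‑13‑methylpentadecane, via (S)‑2‑methylbutylmagnesium bromide 3 (not isolated)
Conditions: Mg, THF, reflux; then slow addition to 2, Li2CuCl4 (3 mol %), THF–NMP, −10 °C → rt
Reagents that add atoms: none
Why: Copper‑catalysed Grignard–alkyl bromide cross‑coupling (Kochi coupling) joins two primary sp3 carbons, slow addition of 3 to an excess of the symmetrical dibromide favours mono‑substitution, and the stereocentre, β to magnesium, is never part of a reacting bond, so the (S) configuration of 1 is carried over.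

**Step 2**
Reactants: 4 (S)‑1‑bromo‑13‑methylpentadecane; 5 β‑propiolactone (oxetan‑2‑one)
Product: 7 (S)‑16‑methyloctadecanoic acid, via (S)‑13‑methylpentadecylmagnesium bromide 6 (not isolated)
Conditions: Mg, THF, 40 °C; CuCl (5 mol %), then 5, THF, −20 → 0 °C; 1 M HCl
Reagents that add atoms: none
Why: Under copper(I) catalysis a primary alkyl Grignard reagent opens β‑propiolactone by SN2 attack at the O–CH2 carbon (strain‑driven alkyl–oxygen cleavage) rather than at the carbonyl, a known three‑carbon homologation to 3‑substituted propanoic acids that installs C3, C4 and the sacrificial carboxyl carbon at once.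

**Step 3**
Reactants: 8 2,3‑dihydroxybenzoic acid
Product: 9 2,3‑diacetoxybenzoic acid
Conditions: Ac2O, cat. H2SO4, 60 °C; then ice‑water
Reagents that add atoms: acetic anhydride, CC(=O)OC(C)=O
Why: Acid‑catalysed O‑acetylation of both phenols (any mixed anhydride at the carboxyl group is hydrolysed on aqueous work‑up) turns the easily oxidised catechol into an electron‑poor bis(aryl acetate).

**Step 4**
Reactants: 9 2,3‑diacetoxybenzoic acid; 10 tert‑butyl 3‑hydroxypropanoate
Product: 12 tert‑butyl 3‑[(2,3‑diacetoxybenzoyl)oxy]propanoate, via 2,3‑diacetoxybenzoyl chloride 11 (not isolated)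
Conditions: (COCl)2, cat. DMF, CH2Cl2, 0 °C → rt, concentrate; then 10, pyridine, CH2Cl2, 0 °C → rt
Reagents that add atoms: none
Why: Acid chloride formation followed by pyridine‑mediated acylation of a primary alcohol is a standard esterification, and the weak base avoids E1cB elimination of the β‑acyloxy ester and acetyl scrambling.

**Step 5**
Reactants: 12 tert‑butyl 3‑[(2,3‑diacetoxybenzoyl)oxy]propanoate
Product: 13 3‑[(2,3‑diacetoxybenzoyl)oxy]propanoic acid
Conditions: TFA–CH2Cl2 (1:2), rt
Reagents that add atoms: none
Why: Acidolysis of the tert‑butyl ester (E1 loss of isobutene) frees the carboxylic acid without base, so the aryl acetates, the benzoate and the elimination‑prone β‑acyloxy unit stay intact.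

**Step 6**
Reactants: 7 (S)‑16‑methyloctadecanoic acid (1 equiv); 13 3‑[(2,3‑diacetoxybenzoyl)oxy]propanoic acid (5 equiv)
Product: 16 (S)‑17‑methylnonadecyl 2,3‑diacetoxybenzoate, via (S)‑15‑methylheptadecyl radical 14 (not isolated), via 2‑(2,3‑diacetoxybenzoyloxy)ethyl radical 15 (not isolated)
Conditions: Me4NOH·5H2O (0.3 equiv per CO2H), acetone, RVC/RVC electrodes, undivided cell, constant current with rapid alternating polarity (square wave, ca. 50 ms per pulse), rt
Reagents that add atoms: none
Why: Mixed Kolbe electrolysis: both carboxylates are oxidised at the carbon electrode, lose CO2 and give the primary radicals 14 and 15, which combine in the radical‑rich layer at the surface to form the C2–C3 CH2–CH2 bond. The closest known reaction type is the Kolbe heterocoupling of a fatty acid with an O‑acylated β‑hydroxy acid, run here in its alternating‑polarity variant in acetone so that no lasting basic cathode layer builds up that could cause E1cB loss of the aroate from 13 or cleave the aryl acetates. No ring is closed and no stereocentre is formed, and C17 lies fourteen bonds from the radical centre and is untouched. Cross‑selectivity is statistical and is secured by the five‑fold excess of the cheap acid 13, while the two symmetrical dimers differ widely in polarity from 16 and should be removable by chromatography. The radical rather than the cationic (Hofer–Moest) pathway is secured because both radicals are unbranched and primary, 15 being made still harder to oxidise by its β‑aroyloxy group, and its only fast rearrangement, the 1,2‑acyloxy (Surzur–Tanner) shift, is degenerate because both carbons of the OCH2CH2 unit are CH2. Chemoselectivity against oxidation of the ring is secured by the ester and the two acetates, which keep the benzene ring electron‑poor.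

**Step 7**
Reactants: 16 (S)‑17‑methylnonadecyl 2,3‑diacetoxybenzoate
Product: 17 gentiside G, (S)‑17‑methylnonadecyl 2,3‑dihydroxybenzoate
Conditions: N2H4·H2O (2.5 equiv), THF, 0 °C → rt, Ar; dilute HCl
Reagents that add atoms: none
Why: Chemoselective hydrazinolysis of aryl acetates: the phenolic esters are far better acyl donors than the conjugated, ortho‑substituted alkyl benzoate, which is deactivated further once the ortho phenol is free (hydrogen‑bonded salicylate), and the remote stereocentre is untouched.

**Compound list**
1 | (S)‑1‑bromo‑2‑methylbutane | CC[C@H](C)CBr | starting material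
2 | 1,11‑dibromoundecane | BrCCCCCCCCCCCBr | starting material
3 | (S)‑2‑methylbutylmagnesium bromide | CC[C@H](C)C[Mg]Br | intermediate
4 | (S)‑1‑bromo‑13‑methylpentadecane | CC[C@H](C)CCCCCCCCCCCCBr | intermediate
5 | β‑propiolactone (oxetan‑2‑one) | O=C1CCO1 | starting material
6 | (S)‑13‑methylpentadecylmagnesium bromide | CC[C@H](C)CCCCCCCCCCCC[Mg]Br | intermediate
7 | (S)‑16‑methyloctadecanoic acid | CC[C@H](C)CCCCCCCCCCCCCCC(=O)O | intermediate
8 | 2,3‑dihydroxybenzoic acid | OC(=O)c1cccc(O)c1O | starting material
9 | 2,3‑diacetoxybenzoic acid | OC(=O)c1cccc(OC(C)=O)c1OC(C)=O | intermediate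
10 | tert‑butyl 3‑hydroxypropanoate | CC(C)(C)OC(=O)CCO | starting material
11 | 2,3‑diacetoxybenzoyl chloride | ClC(=O)c1cccc(OC(C)=O)c1OC(C)=O | intermediate
12 | tert‑butyl 3‑[(2,3‑diacetoxybenzoyl)oxy]propanoate | CC(C)(C)OC(=O)CCOC(=O)c1cccc(OC(C)=O)c1OC(C)=O | intermediate
13 | 3‑[(2,3‑diacetoxybenzoyl)oxy]propanoic acid | OC(=O)CCOC(=O)c1cccc(OC(C)=O)c1OC(C)=O | intermediate
14 | (S)‑15‑methylheptadecyl radical | CC[C@H](C)CCCCCCCCCCCCC[CH2] | intermediate
15 | 2‑(2,3‑diacetoxybenzoyloxy)ethyl radical | [CH2]COC(=O)c1cccc(OC(C)=O)c1OC(C)=O | intermediate
16 | (S)‑17‑methylnonadecyl 2,3‑diacetoxybenzoate | CC[C@H](C)CCCCCCCCCCCCCCCCOC(=O)c1cccc(OC(C)=O)c1OC(C)=O | intermediate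
17 | gentiside G, (S)‑17‑methylnonadecyl 2,3‑dihydroxybenzoate | CC[C@H](C)CCCCCCCCCCCCCCCCOC(=O)c1cccc(O)c1O | target

**Total step count:** 7. **Longest linear sequence:** 5 (steps 3, 4, 5, 6, 7).

**Steps most likely to fail**

**Step 6.**
- **What may go wrong:** homocoupling may outweigh the cross‑coupling, and the radicals may be over‑oxidised to cations. The electrodes may attack the aroyl ring or strip the acetates. The waxy product may foul the electrodes.
- **Fallback:** leave the oxidative radical–radical manifold for a reductive, nickel‑mediated one.
- **Course:** it sets out from 7 and 13. Each acid is activated with N‑hydroxyphthalimide and DIC (cat. DMAP, CH2Cl2), giving 1,3‑dioxoisoindolin‑2‑yl (S)‑16‑methyloctadecanoate F1 and 1,3‑dioxoisoindolin‑2‑yl 3‑[(2,3‑diacetoxybenzoyl)oxy]propanoate F2.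
- **Coupling:** the two redox‑active esters (F2 in excess) are joined by nickel‑electrocatalytic doubly decarboxylative sp3–sp3 coupling (Ni(II)/terpyridine‑type ligand, sacrificial Mg anode, RVC cathode, DMF). The same C2–C3 bond is formed under net reduction, where the arene cannot be oxidised.
- **Return:** the fallback comes back to the route at 16.

**Step 1.**
- **What may go wrong:** both ends of the dibromide may be substituted, the Grignard reagent may undergo Wurtz‑type homocoupling, and the product may be hard to separate from the equally non‑polar excess of 2.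
- **Fallback:** use a linker with two different ends.
- **Course:** it sets out from 1 (as its Grignard reagent 3). Commercial 11‑bromoundecan‑1‑ol is deprotonated with i‑PrMgCl to chloromagnesium 11‑bromoundecan‑1‑olate F3. This is coupled with 3 under Li2CuCl4 catalysis to (S)‑13‑methylpentadecan‑1‑ol F4, whose hydroxyl group gives a polarity handle for purification.
- **Return:** an Appel reaction (CBr4, PPh3, CH2Cl2) then brings the fallback back to the route at 4.

**Step 2.**
- **What may go wrong:** the Grignard reagent may attack the lactone carbonyl (acyl–oxygen cleavage), magnesium bromide may open the ring, or the product carboxylate may start oligomerisation of the lactone.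
- **Fallback:** a radical instead of a polar three‑carbon homologation.
- **Course:** it sets out from 4. A Giese addition of the derived primary radical to methyl acrylate ((Me3Si)3SiH, AIBN, toluene, 80 °C, slow addition) gives methyl (S)‑16‑methyloctadecanoate F5.
- **Return:** saponification (LiOH, THF–H2O) brings the fallback back to the route at 7.

**Further compounds**
F1 | step 6 | 1,3‑dioxoisoindolin‑2‑yl (S)‑16‑methyloctadecanoate | CC[C@H](C)CCCCCCCCCCCCCCC(=O)ON1C(=O)c2ccccc2C1=O
F2 | step 6 | 1,3‑dioxoisoindolin‑2‑yl 3‑[(2,3‑diacetoxybenzoyl)oxy]propanoate | CC(=O)Oc1cccc(C(=O)OCCC(=O)ON2C(=O)c3ccccc3C2=O)c1OC(C)=O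
F3 | step 1 | chloromagnesium 11‑bromoundecan‑1‑olate | Cl[Mg]OCCCCCCCCCCCBr
F4 | step 1 | (S)‑13‑methylpentadecan‑1‑ol | CC[C@H](C)CCCCCCCCCCCCO
F5 | step 2 | methyl (S)‑16‑methyloctadecanoate | CC[C@H](C)CCCCCCCCCCCCCCC(=O)OC
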